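## The problem

Compound 12 is a phenylcoumaran-type neolignan. Its core is a 2,3-dihydrobenzofuran whose benzo ring (ring A) carries an allyl group at C5 and a methoxy group at C7; C2 bears a 4-hydroxy-3-methoxyphenyl group (ring C), and C3 bears a CH2–O arm to a 4-allyl-2-methoxyphenyl ring (ring B). The only stereocentres are the adjacent C2 (S) and C3 (R), trans across the five-membered ring. C3 has no carbonyl next to it, so a wrong relative configuration cannot be repaired by equilibration once the side chain is an ether; the two centres must be set together, or one must dictate the other through a stereospecific bond formation. C2 is a benzylic ether para to the ring C oxygen and can ionise towards a quinone methide under acid, or under hot base once the phenol is free, so the phenol should be unveiled last and gently. The two allyl groups are the other fragile feature: they are reduced by hydrogen, migrate into conjugation under palladium hydrides or strong base, and react with aryl–palladium species and metal carbenes. The structural opening lies on ring A: O1 sits on C7a and C3 on the neighbouring C3a, with the C7 methoxy on the other flank of C7a. This is the ipso/ortho pair that a palladium–norbornene relay installs on an ortho-substituted aryl iodide, and the O1–C2–C3 unit is an epoxide in disguise.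

## Retrosynthesis

**12 from 11.** No skeletal bond is cut; the ring C phenol is masked as pivalate 11. An ester is preferred to a silyl ether for three reasons: it is inert to zerovalent palladium, it comes off by methanolysis at room temperature, and it turns the ring C oxygen into an electron-poor substituent, which matters two stages earlier. The forward step must free the phenol without moving the allyl double bonds or ionising C2.

**11 from 10.** Both aryl–allyl bonds (C5–CH2 on ring A and C4–CH2 on ring B) are cut together, giving dichloride 10. Allyl groups carried from the start would meet the semihydrogenation, the epoxidation oxidant and, worst, the aryl–palladium intermediates of the ring-forming step. Chlorides are silent in all of these and let one operation serve both rings. The forward reaction is a twofold Suzuki–Miyaura allylation of electron-rich aryl chlorides that must not isomerise the product to propenyl arenes.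

**10 from 8 and 9.** C3–C3a and O1–C7a are cut in one operation, giving aryl iodide 9 and cis-epoxide 8. Cutting O1–C2 or C2–C3 instead leaves an open-chain or carbene precursor that is built linearly, and the latter delivers the cis ring first. The chosen cut halves the molecule, uses commercial 9 as all of ring A, and stores both stereocentres in an epoxide whose cis geometry becomes trans by inversion at C3. The forward reaction must open 8 at C3 and not at benzylic C2, with clean inversion, and must engage C–I but not C–Cl. The pivaloyloxy group of 8 is chosen for this step: with a silyl ether para to C2 the epoxide would ionise at the benzylic carbon, which the ester prevents.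

**8 from 7.** The two epoxide C–O bonds are cut, leading to the achiral Z-alkene 7. Z-configured aryl alkenes are the preferred substrates of (salen)manganese epoxidation. A dihydroxylation route would need the E-alkene and a regioselective ring closure in which any regiochemical leakage costs enantiomeric purity. The forward step must distinguish the alkene faces and keep the cis geometry.

**7 from 6, and 6 from 2 and 5.** The alkene is traced to alkyne 6, since syn delivery of hydrogen gives Z geometry more reliably than olefination with a semi-stabilised benzylic ylide. The C(sp2)–C(sp) bond of 6 is cut to aryl iodide 2 and propargyl ether 5, a Sonogashira coupling at room temperature that leaves the C–Cl bond alone.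

**2 from 1, and 5 from 3 and 4.** An O–acyl and an O–alkyl bond are cut. Phenol 1, phenol 3 and propargyl bromide 4 are commercial, and both forward steps are routine phenoxide chemistry.

## Roads not taken

**Alternative 1:** The ring C–C2 bond and the C3–carbonyl bond are cut across the C2=C3 bond of a preformed benzofuran, 5-bromo-7-methoxy-1-benzofuran A1.
- Forward step: the cationic aryl–palladium species from 3-methoxy-4-(triisopropylsilyloxy)benzenediazonium tetrafluoroborate A2 and Pd(O2CCF3)2 with a chiral pyridine–oxazoline ligand would add across the furan double bond, aryl to C2. The benzylic C3–palladium bond, left without a syn β-hydrogen, would be trapped by CO and methanol to give the cis ester A3 (methyl (2S,3R)-5-bromo-7-methoxy-2-[3-methoxy-4-(triisopropylsilyloxy)phenyl]-2,3-dihydro-1-benzofuran-3-carboxylate).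
- Merits: the building blocks are flat and cheap, no ring has to be closed, and ring B can be attached later as an intact allyl-bearing phenol, which saves one late cross-coupling. In these respects it is better than the chosen plan, which needs a five-step epoxide.
- Weak points: methoxycarbonylation of the aryl–palladium species before it meets the alkene is a fast known process. Face selection on a benzofuran in a three-component reaction is unproven. The syn addition gives the cis ester, so epimerisation, reduction, etherification, allylation of the bromide and desilylation follow.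
- Comparison: both key steps are beyond precedent, so neither is the safer. The chosen plan offers the trans ring directly, with the C3 arm in final form and two steps to the target.

**Alternative 2:** The C2–C3 bond is cut, leading to methyl 2-[5-allyl-3-methoxy-2-[[3-methoxy-4-(methoxymethoxy)phenyl]methoxy]phenyl]-2-diazoacetate A4.
- Forward step: Rh2(S-PTTL)4 or its enantiomer generates the rhodium carbene, which inserts into the benzylic ether C–H and closes the ring as the cis ester A5 (methyl (2S,3R)-5-allyl-7-methoxy-2-[3-methoxy-4-(methoxymethoxy)phenyl]-2,3-dihydro-1-benzofuran-3-carboxylate).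
- Merits: this is established chemistry for exactly this ring system, with dependable enantio- and cis-selectivity, and the ring A allyl group can be present from the start. In reliability it is clearly better than the chosen plan.
- Weak points: the diazo ester is built linearly from an ortho-oxygenated arylacetate. The cis ester must be epimerised at C3, reduced and etherified. The carbene can also engage a terminal alkene of another molecule.
- Comparison: the chosen plan sets convergence and a sequence of eight steps against the greater certainty of this road. Its chemistry is kept as the fallback for the key step.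

**Alternative 3:** The O1–C7a bond is cut, leading to (1S,2R)-2-(5-allyl-2-bromo-3-methoxyphenyl)-3-(4-allyl-2-methoxyphenoxy)-1-[3-methoxy-4-(methoxymethoxy)phenyl]propan-1-ol A6, a syn aldol-derived alcohol.
- Forward step: CuI with 1,10-phenanthroline and Cs2CO3 couples the benzylic alkoxide with the ring A bromide to give the methoxymethyl ether of the target, A7.
- Merits: both stereocentres come from a dependable auxiliary aldol reaction, and the ring closure touches neither. Stereochemically it is safer than the chosen plan.
- Weak points: it needs a ring A arylacetic acid with bromine between the methoxy group and the side chain, a stoichiometric auxiliary, and a copper coupling at a doubly flanked bromide in hot carbonate base, where the allyl groups can migrate.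
- Comparison: the chosen plan sets catalytic asymmetric induction, a shorter convergent sequence and the absence of allyl groups during all palladium and base chemistry before the last two steps against it.

Key step: step 6

Assumption: the (R,R)-configured (salen)MnCl catalyst is taken to give the (2R,3S)-epoxide by analogy with cis-β-methylstyrene; should the sense prove opposite, the (S,S)-catalyst would be used.

## Route

Step 1
Reactants: 1 4-iodo-2-methoxyphenol
Product: 2 4-iodo-2-methoxyphenyl pivalate
Conditions: pivaloyl chloride, K2CO3, acetone, rt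
Reagents that add atoms: pivaloyl chloride, CC(C)(C)C(Cl)=O
Why: O-acylation of a phenoxide with an acid chloride; the pivalate is inert to zerovalent palladium and makes the ring C oxygen an electron-poor substituent for steps 5 and 6.

Step 2
Reactants: 3 4-chloro-2-methoxyphenol; 4 propargyl bromide
Product: 5 4-chloro-2-methoxy-1-(prop-2-yn-1-yloxy)benzene
Conditions: K2CO3, acetone, reflux
Reagents that add atoms: none
Why: Williamson ether synthesis; the phenoxide displaces the propargylic bromide in an SN2 reaction, and carbonate is too weak to isomerise the product to the allene.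

Step 3
Reactants: 2 4-iodo-2-methoxyphenyl pivalate; 5 4-chloro-2-methoxy-1-(prop-2-yn-1-yloxy)benzene
Product: 6 4-[3-(4-chloro-2-methoxyphenoxy)prop-1-yn-1-yl]-2-methoxyphenyl pivalate
Conditions: PdCl2(PPh3)2 (cat.), CuI (cat.), Et3N, THF, rt, degassed
Reagents that add atoms: none
Why: Sonogashira coupling of an aryl iodide with a terminal alkyne at room temperature; the C–Cl bond and the aryl ester are not touched under these conditions.

Step 4
Reactants: 6 4-[3-(4-chloro-2-methoxyphenoxy)prop-1-yn-1-yl]-2-methoxyphenyl pivalate
Product: 7 4-[(1Z)-3-(4-chloro-2-methoxyphenoxy)prop-1-en-1-yl]-2-methoxyphenyl pivalate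
Conditions: H2 (1 atm), Pd/CaCO3 poisoned with Pb(OAc)2, quinoline, EtOAc, rt
Reagents that add atoms: none
Why: Lindlar-type semihydrogenation; syn delivery of hydrogen on the poisoned palladium surface gives the Z-alkene and stops there, and the poisoned catalyst does not hydrogenolyse the aryl chloride or the allylic aryl ether.

Step 5
Reactants: 7 4-[(1Z)-3-(4-chloro-2-methoxyphenoxy)prop-1-en-1-yl]-2-methoxyphenyl pivalate
Product: 8 4-[(2R,3S)-3-[(4-chloro-2-methoxyphenoxy)methyl]oxiran-2-yl]-2-methoxyphenyl pivalate (cis-epoxide)
Conditions: (R,R)-[N,N′-bis(3,5-di-tert-butylsalicylidene)-1,2-cyclohexanediaminato]MnCl (cat.), 4-phenylpyridine N-oxide, NaOCl (aq, pH 11.3), CH2Cl2, 0 °C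
Reagents that add atoms: sodium hypochlorite, [Na+].[O-]Cl
Why: Jacobsen epoxidation of a Z-configured aryl alkene, the best substrate class for (salen)manganese catalysts; the chiral ligand differentiates the alkene faces in a side-on approach to the manganese oxo species and sets C2 and C3 together, and oxygen transfer with retention of the Z geometry gives the cis-epoxide, the N-oxide additive limiting leakage to the trans isomer.

Step 6
Reactants: 8 4-[(2R,3S)-3-[(4-chloro-2-methoxyphenoxy)methyl]oxiran-2-yl]-2-methoxyphenyl pivalate; 9 4-chloro-1-iodo-2-methoxybenzene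
Product: 10 4-[(2S,3R)-5-chloro-3-[(4-chloro-2-methoxyphenoxy)methyl]-7-methoxy-2,3-dihydro-1-benzofuran-2-yl]-2-methoxyphenyl pivalate (trans)
Conditions: Pd(OAc)2 (cat.), XPhos, potassium 5-norbornene-2-carboxylate (cat.), K2CO3, NMP, 80 °C, 9 in excess
Reagents that add atoms: none
Why: Proposed new method: oxidative addition of 9 to zerovalent palladium, norbornene insertion and palladation of the C–H ortho to iodine give an aryl–norbornyl palladacycle of divalent palladium, which opens 8 at C3 by backside attack to a tetravalent palladium alkyl; C–C reductive elimination forms C3–C3a, norbornene is expelled by β-carbon elimination once both ortho positions are filled, and the aryl–palladium alkoxide forms O1–C7a by C–O reductive elimination. The closest known reaction type is the palladium/norbornene (Catellani-type) annulation of ortho-substituted aryl iodides with terminal epoxides to 2-substituted 2,3-dihydrobenzofurans; opening of an internal epoxide at a secondary carbon has not been shown. The dihydrofuran ring closes by reductive elimination from a six-membered oxapalladacycle, an intramolecular aryl etherification. C2 keeps its C–O bond and the configuration it has in the epoxide, and the new stereocentre C3 is set by the inversion that the SN2 opening imposes, so the cis (2R,3S)-epoxide should give the trans (2S,3R)-product (the descriptor at C2 changes only because the CIP priorities change). The step needs attack at C3 and not at benzylic C2: the pivaloyloxy group para to C2 removes the oxygen push that a silyl ether would supply and so closes the ionising (SN1-like, Meinwald) channel, and the bulky palladium nucleophile is expected to prefer the carbon bearing the CH2OAr arm over the one bearing the aryl ring. It also needs C–I over C–Cl selectivity, secured by the reactivity gap of the halides and the excess of 9, and the C7 methoxy of 9 as the ortho substituent that forces norbornene extrusion and stops a second alkylation.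

Step 7
Reactants: 10 4-[(2S,3R)-5-chloro-3-[(4-chloro-2-methoxyphenoxy)methyl]-7-methoxy-2,3-dihydro-1-benzofuran-2-yl]-2-methoxyphenyl pivalate
Product: 11 4-[(2S,3R)-7-methoxy-3-{[2-methoxy-4-(prop-2-en-1-yl)phenoxy]methyl}-5-(prop-2-en-1-yl)-2,3-dihydro-1-benzofuran-2-yl]-2-methoxyphenyl pivalate
Conditions: allylB(pin), Pd(OAc)2 (cat.), XPhos, CsF, 1,4-dioxane, 80 °C
Reagents that add atoms: allylboronic acid pinacol ester, C=CCB1OC(C)(C)C(C)(C)O1
Why: Twofold Suzuki–Miyaura allylation of aryl chlorides; the bulky dialkylbiarylphosphine promotes oxidative addition into the electron-rich C–Cl bonds and fast reductive elimination from the aryl–allyl palladium intermediate, fluoride activation under anhydrous conditions spares the pivalate, and no stereocentre is touched.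

Step 8
Reactants: 11 4-[(2S,3R)-7-methoxy-3-{[2-methoxy-4-(prop-2-en-1-yl)phenoxy]methyl}-5-(prop-2-en-1-yl)-2,3-dihydro-1-benzofuran-2-yl]-2-methoxyphenyl pivalate
Product: 12 4-[(2S,3R)-7-methoxy-3-{[2-methoxy-4-(prop-2-en-1-yl)phenoxy]methyl}-5-(prop-2-en-1-yl)-2,3-dihydro-1-benzofuran-2-yl]-2-methoxyphenol
Conditions: K2CO3 (cat.), MeOH/THF, rt
Reagents that add atoms: none
Why: Base-catalysed transesterification of an aryl ester with methanol; the phenoxide is a good leaving group, so the pivalate should leave at room temperature, where the allyl groups do not migrate and the C2–O1 bond is not at risk.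

## Compound list

1 | 4-iodo-2-methoxyphenol | COc1cc(I)ccc1O | starting material
2 | 4-iodo-2-methoxyphenyl pivalate (2,2-dimethylpropanoate) | COc1cc(I)ccc1OC(=O)C(C)(C)C | intermediate
3 | 4-chloro-2-methoxyphenol | COc1cc(Cl)ccc1O | starting material
4 | propargyl bromide (3-bromoprop-1-yne) | C#CCBr | starting material
5 | 4-chloro-2-methoxy-1-(prop-2-yn-1-yloxy)benzene | C#CCOc1ccc(Cl)cc1OC | intermediate
6 | 4-[3-(4-chloro-2-methoxyphenoxy)prop-1-yn-1-yl]-2-methoxyphenyl pivalate | COc1cc(C#CCOc2ccc(Cl)cc2OC)ccc1OC(=O)C(C)(C)C | intermediate
7 | 4-[(1Z)-3-(4-chloro-2-methoxyphenoxy)prop-1-en-1-yl]-2-methoxyphenyl pivalate | COc1cc(/C=C\COc2ccc(Cl)cc2OC)ccc1OC(=O)C(C)(C)C | intermediate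
8 | 4-[(2R,3S)-3-[(4-chloro-2-methoxyphenoxy)methyl]oxiran-2-yl]-2-methoxyphenyl pivalate (cis) | COc1cc(Cl)ccc1OC[C@@H]1O[C@@H]1c1ccc(OC(=O)C(C)(C)C)c(OC)c1 | intermediate
9 | 4-chloro-1-iodo-2-methoxybenzene | COc1cc(Cl)ccc1I | starting material
10 | 4-[(2S,3R)-5-chloro-3-[(4-chloro-2-methoxyphenoxy)methyl]-7-methoxy-2,3-dihydro-1-benzofuran-2-yl]-2-methoxyphenyl pivalate (trans) | COc1cc(Cl)ccc1OC[C@H]1c2cc(Cl)cc(OC)c2O[C@@H]1c1ccc(OC(=O)C(C)(C)C)c(OC)c1 | intermediate
11 | 4-[(2S,3R)-7-methoxy-3-{[2-methoxy-4-(prop-2-en-1-yl)phenoxy]methyl}-5-(prop-2-en-1-yl)-2,3-dihydro-1-benzofuran-2-yl]-2-methoxyphenyl pivalate | C=CCc1ccc(OC[C@H]2c3cc(CC=C)cc(OC)c3O[C@@H]2c2ccc(OC(=O)C(C)(C)C)c(OC)c2)c(OC)c1 | intermediate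
12 | 4-[(2S,3R)-7-methoxy-3-{[2-methoxy-4-(prop-2-en-1-yl)phenoxy]methyl}-5-(prop-2-en-1-yl)-2,3-dihydro-1-benzofuran-2-yl]-2-methoxyphenol | C=CCc1ccc(OC[C@H]2c3cc(CC=C)cc(OC)c3O[C@@H]2c2ccc(O)c(OC)c2)c(OC)c1 | target

## Step count and least certain steps

Total: 8 steps. Longest linear sequence: 7 steps (1 → 2 → 6 → 7 → 8 → 10 → 11 → 12, or equally from 3 through 5).

**Step 6 (key step, proposed new method).**
- What may go wrong: the palladacycle may attack the benzylic carbon of the epoxide, which is the electronically preferred site. The internal epoxide may react too slowly, so that the palladacycle is lost to protodepalladation or aryl–aryl coupling. The epoxide may rearrange to a ketone under Lewis-acidic palladium or potassium species. Iodide may open the epoxide first, so that a second inversion erodes the trans selectivity.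
- Fallback (known chemistry): it sets out from phenol 3 and comes back at 10.
  - Iodination ortho to the hydroxyl (N-iodosuccinimide, TsOH cat., MeCN) should give 4-chloro-2-iodo-6-methoxyphenol F1.
  - Vanillyl alcohol is acylated on the phenoxide only (pivaloyl chloride, aqueous NaOH/CH2Cl2) to 4-(hydroxymethyl)-2-methoxyphenyl pivalate F2.
  - Mitsunobu etherification of F1 with F2 (PPh3, DIAD, THF) gives 4-[(4-chloro-2-iodo-6-methoxyphenoxy)methyl]-2-methoxyphenyl pivalate F3.
  - Palladium-catalysed coupling of the aryl iodide with methyl diazoacetate (Pd(PPh3)4, Ag2CO3, Et3N, toluene) gives methyl 2-[5-chloro-3-methoxy-2-[(3-methoxy-4-pivaloyloxyphenyl)methoxy]phenyl]-2-diazoacetate F4.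
  - Rh2(S-PTTL)4 or its enantiomer, chosen to set C2 as in 10, effects carbene insertion into the benzylic ether C–H to the cis ester methyl (2S,3R)-5-chloro-7-methoxy-2-(3-methoxy-4-pivaloyloxyphenyl)-2,3-dihydro-1-benzofuran-3-carboxylate F5.
  - NaOMe in MeOH epimerises C3 and removes the pivalate, giving methyl (2S,3S)-5-chloro-2-(4-hydroxy-3-methoxyphenyl)-7-methoxy-2,3-dihydro-1-benzofuran-3-carboxylate F6.
  - LiAlH4 reduces the ester to 4-[(2S,3R)-5-chloro-3-(hydroxymethyl)-7-methoxy-2,3-dihydro-1-benzofuran-2-yl]-2-methoxyphenol F7.
  - Phenoxide-selective acylation (pivaloyl chloride, aqueous NaOH/CH2Cl2) gives 4-[(2S,3R)-5-chloro-3-(hydroxymethyl)-7-methoxy-2,3-dihydro-1-benzofuran-2-yl]-2-methoxyphenyl pivalate F8.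
  - Mitsunobu etherification of F8 with 3 gives 10.

**Step 5.**
- What may go wrong: face selectivity may be incomplete. Stepwise oxygen transfer through a benzylic radical may cost part of the cis geometry, and the trans-epoxide would lead to the cis ring in step 6. The epoxide may open hydrolytically during isolation.
- Fallback: it sets out from 2 and comes back at 8.
  - Sonogashira coupling of 2 with propargyl alcohol gives 4-(3-hydroxyprop-1-yn-1-yl)-2-methoxyphenyl pivalate F9.
  - Semihydrogenation as in step 4 gives 4-[(1Z)-3-hydroxyprop-1-en-1-yl]-2-methoxyphenyl pivalate F10.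
  - Sharpless asymmetric epoxidation (Ti(OiPr)4, L-(+)-diethyl tartrate, t-BuOOH, 4 Å sieves, CH2Cl2, −20 °C) is strictly stereospecific for the alkene geometry and should give 4-[(2R,3S)-3-(hydroxymethyl)oxiran-2-yl]-2-methoxyphenyl pivalate F11.
  - Mitsunobu etherification of the primary alcohol with 3 gives 8 without touching the epoxide.

**Step 7.**
- What may go wrong: coupling of the two deactivated chlorides may be incomplete. Palladium hydrides may move the allyl double bond into conjugation. Fluoride may remove part of the pivalate.
- Fallback: it sets out from 10 and comes back at 11, with reversed polarity.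
  - Miyaura borylation of both C–Cl bonds (Pd2(dba)3, XPhos, B2pin2, KOAc, dioxane, 100 °C) gives the bis(boronate) 4-[(2S,3R)-7-methoxy-3-{[2-methoxy-4-(4,4,5,5-tetramethyl-1,3,2-dioxaborolan-2-yl)phenoxy]methyl}-5-(4,4,5,5-tetramethyl-1,3,2-dioxaborolan-2-yl)-2,3-dihydro-1-benzofuran-2-yl]-2-methoxyphenyl pivalate F12.
  - Coupling with allyl bromide (Pd(PPh3)4, CsF, THF, 50 °C) gives 11 at a lower temperature.

**Step 4.**
- What may go wrong: over-reduction to the saturated chain, Z-to-E isomerisation on the catalyst, or hydrogenolysis of the propargylic C–O bond.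
- Fallback: it sets out from 5 and comes back at 7.
  - Rhodium-catalysed trans-hydroboration of the terminal alkyne ([Rh(cod)Cl]2, P(iPr)3, Et3N, pinacolborane, cyclohexane, rt) gives 2-[(1Z)-3-(4-chloro-2-methoxyphenoxy)prop-1-en-1-yl]-4,4,5,5-tetramethyl-1,3,2-dioxaborolane F13.
  - Suzuki–Miyaura coupling with 2 (Pd(PPh3)4, CsF, THF, 60 °C) gives 7 with retention of the alkene geometry.

## Further compounds

F1 | step 6 | 4-chloro-2-iodo-6-methoxyphenol | COc1cc(Cl)cc(I)c1O
F2 | step 6 | 4-(hydroxymethyl)-2-methoxyphenyl pivalate | COc1cc(CO)ccc1OC(=O)C(C)(C)C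
F3 | step 6 | 4-[(4-chloro-2-iodo-6-methoxyphenoxy)methyl]-2-methoxyphenyl pivalate | COc1cc(COc2c(I)cc(Cl)cc2OC)ccc1OC(=O)C(C)(C)C
F4 | step 6 | methyl 2-[5-chloro-3-methoxy-2-[(3-methoxy-4-pivaloyloxyphenyl)methoxy]phenyl]-2-diazoacetate | COC(=O)C(=[N+]=[N-])c1cc(Cl)cc(OC)c1OCc1ccc(OC(=O)C(C)(C)C)c(OC)c1
F5 | step 6 | methyl (2S,3R)-5-chloro-7-methoxy-2-(3-methoxy-4-pivaloyloxyphenyl)-2,3-dihydro-1-benzofuran-3-carboxylate (cis) | COC(=O)[C@@H]1c2cc(Cl)cc(OC)c2O[C@@H]1c1ccc(OC(=O)C(C)(C)C)c(OC)c1
F6 | step 6 | methyl (2S,3S)-5-chloro-2-(4-hydroxy-3-methoxyphenyl)-7-methoxy-2,3-dihydro-1-benzofuran-3-carboxylate (trans) | COC(=O)[C@H]1c2cc(Cl)cc(OC)c2O[C@@H]1c1ccc(O)c(OC)c1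
F7 | step 6 | 4-[(2S,3R)-5-chloro-3-(hydroxymethyl)-7-methoxy-2,3-dihydro-1-benzofuran-2-yl]-2-methoxyphenol | OC[C@H]1c2cc(Cl)cc(OC)c2O[C@@H]1c1ccc(O)c(OC)c1
F8 | step 6 | 4-[(2S,3R)-5-chloro-3-(hydroxymethyl)-7-methoxy-2,3-dihydro-1-benzofuran-2-yl]-2-methoxyphenyl pivalate | OC[C@H]1c2cc(Cl)cc(OC)c2O[C@@H]1c1ccc(OC(=O)C(C)(C)C)c(OC)c1
F9 | step 5 | 4-(3-hydroxyprop-1-yn-1-yl)-2-methoxyphenyl pivalate | COc1cc(C#CCO)ccc1OC(=O)C(C)(C)C
F10 | step 5 | 4-[(1Z)-3-hydroxyprop-1-en-1-yl]-2-methoxyphenyl pivalate | COc1cc(/C=C\CO)ccc1OC(=O)C(C)(C)C
F11 | step 5 | 4-[(2R,3S)-3-(hydroxymethyl)oxiran-2-yl]-2-methoxyphenyl pivalate (cis) | OC[C@@H]1O[C@@H]1c1ccc(OC(=O)C(C)(C)C)c(OC)c1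
F12 | step 7 | 4-[(2S,3R)-7-methoxy-3-{[2-methoxy-4-(4,4,5,5-tetramethyl-1,3,2-dioxaborolan-2-yl)phenoxy]methyl}-5-(4,4,5,5-tetramethyl-1,3,2-dioxaborolan-2-yl)-2,3-dihydro-1-benzofuran-2-yl]-2-methoxyphenyl pivalate | COc1cc(B2OC(C)(C)C(C)(C)O2)ccc1OC[C@H]1c2cc(B3OC(C)(C)C(C)(C)O3)cc(OC)c2O[C@@H]1c1ccc(OC(=O)C(C)(C)C)c(OC)c1
F13 | step 4 | 2-[(1Z)-3-(4-chloro-2-methoxyphenoxy)prop-1-en-1-yl]-4,4,5,5-tetramethyl-1,3,2-dioxaborolane | COc1cc(Cl)ccc1OC/C=C\B1OC(C)(C)C(C)(C)O1
A1 | alternative 1 | 5-bromo-7-methoxy-1-benzofuran | COc1cc(Br)cc2ccoc12
A2 | alternative 1 | 3-methoxy-4-(triisopropylsilyloxy)benzenediazonium tetrafluoroborate | COc1cc([N+]#N)ccc1O[Si](C(C)C)(C(C)C)C(C)C.F[B-](F)(F)F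
A3 | alternative 1 | methyl (2S,3R)-5-bromo-7-methoxy-2-[3-methoxy-4-(triisopropylsilyloxy)phenyl]-2,3-dihydro-1-benzofuran-3-carboxylate (cis) | COC(=O)[C@@H]1c2cc(Br)cc(OC)c2O[C@@H]1c1ccc(O[Si](C(C)C)(C(C)C)C(C)C)c(OC)c1
A4 | alternative 2 | methyl 2-[5-allyl-3-methoxy-2-[[3-methoxy-4-(methoxymethoxy)phenyl]methoxy]phenyl]-2-diazoacetate | COC(=O)C(=[N+]=[N-])c1cc(CC=C)cc(OC)c1OCc1ccc(OCOC)c(OC)c1
A5 | alternative 2 | methyl (2S,3R)-5-allyl-7-methoxy-2-[3-methoxy-4-(methoxymethoxy)phenyl]-2,3-dihydro-1-benzofuran-3-carboxylate (cis) | COC(=O)[C@@H]1c2cc(CC=C)cc(OC)c2O[C@@H]1c1ccc(OCOC)c(OC)c1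
A6 | alternative 3 | (1S,2R)-2-(5-allyl-2-bromo-3-methoxyphenyl)-3-(4-allyl-2-methoxyphenoxy)-1-[3-methoxy-4-(methoxymethoxy)phenyl]propan-1-ol | C=CCc1ccc(OC[C@@H](c2cc(CC=C)cc(OC)c2Br)[C@H](O)c2ccc(OCOC)c(OC)c2)c(OC)c1
A7 | alternative 3 | (2S,3R)-5-allyl-3-[(4-allyl-2-methoxyphenoxy)methyl]-7-methoxy-2-[3-methoxy-4-(methoxymethoxy)phenyl]-2,3-dihydro-1-benzofuran | C=CCc1ccc(OC[C@H]2c3cc(CC=C)cc(OC)c3O[C@@H]2c2ccc(OCOC)c(OC)c2)c(OC)c1
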